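3.88 d: that is how long Sunday's flask would take to halve its electrophile if the 80 % left at 30.0 h marked a steady pace. Call it the running half-life. Tuesday's flask, with half the buffer acid, reads 3.88 d from its 83 % at 25.0 h, so on this measure the two runs do not part.

| setting | Sunday's | Tuesday's | flask |
|---|---|---|---|
| electrophile | 0.050 M | 0.050 M | 0.050 M |
| nucleophile | 0.075 M | 0.075 M | 0.0750 M |
| buffer base | 0.010 M | 0.010 M | 0.0100 M |
| buffer acid | 5 mM | 2.5 mM | 5.00 mM |
| remark | the very flask that is asked about, followed so far | run made earlier |  |
| time |  |  | 2.5 d |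

| run | time / h | electrophile / % | product / % |
|---|---|---|---|
| Sunday's | 2.50 | 96 | 4 |
| Sunday's | 4.00 | 96 | 2 |
| Sunday's | 6.00 | 95 | 7 |
| Sunday's | 10.0 | 94 | 6 |
| Sunday's | 20.0 | 84 | 14 |
| Sunday's | 30.0 | 80 | 20 |
| Tuesday's | 4.00 | 95 | 4 |
| Tuesday's | 8.00 | 92 | 8 |
| Tuesday's | 12.0 | 91 | 12 |
| Tuesday's | 15.0 | 88 | 14 |
| Tuesday's | 20.0 | 85 | 16 |
| Tuesday's | 25.0 | 83 | 18 |

(readings scatter by 1.5 percentage points)

- what was read earlier has a scatter of 1.5 percentage points, one standard deviation
- the earlier runs do not show the pH; that part of a forecast is a guess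

- part of the electrophile that has reacted at 2.5 d
- pH of the solution at 2.5 d

Held steady, that pace gives 36.0 % reacted at 2.5 d. But I take the pace to follow the nucleophile, an assumption the readings do not test, so put that answer back in. Counting one nucleophile per reacted electrophile, you get a mean of 0.0700 M during Sunday's run and 0.0610 M from there on. The half-life stretches to 4.46 d, and I commit to 34.1 %.

The forecast stands lower, at 28 % (22 % to 37 %), with pH 4.5 (2.8 to 6.5): past 20% conversion “the buffer is gone and the pH should fall sharply, unless the nucleophile takes up the protons”.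

The flask gives 31.7 % reacted and pH 6.28.

    buffer acid ⇌ buffer base + acid, settled at all times (K = 2.50 × 10⁻⁷ M)
    protonated nucleophile ⇌ nucleophile + acid, settled at all times (K = 1.60 × 10⁻⁶ M)
    electrophile + nucleophile → acid + product + leaving group (k = 0.130 M⁻¹ h⁻¹)
    nucleophile + leaving group ⇌ idle adduct, settled at all times (K = 1700 M⁻¹)

In the asked flask the step from electrophile and nucleophile to product gives the electrophile a half-life of 3.0 d as charged, but 6.8 d at 2.50 d, twice as long. By then unbound nucleophile in that flask stands at 44 % of its charge. In this flask the running half-life from 1.25 d to 2.50 d is 5.64 d, longer than my second pass. Left until 10 d, the neighbouring flask holds 47.3 % of its electrophile, which puts the running half-life from 2.5 d on at 14.2 d.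

The runs stem from a simulated flask for an exercise, and the scatter is random.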